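All runs are calculated with made-up constants, and the scatter is random.

Friday's run has a leftover: it stops short of the whole charge, and its product no longer climbs.

| flask | starting material | protic impurity | free enzyme | temperature | remark | time |
|---|---|---|---|---|---|---|
| Saturday's | 0.10 M | 0.050 M | 5 µM | −25 °C | run made earlier |  |
| Friday's | 0.10 M | 0.050 M | 20 µM | 5 °C | run made earlier |  |
| cedar | 0.10 M | 0.0500 M | 10 µM | −20 °C |  | 15 d |
| oak | 0.10 M | 0.0500 M | 10 µM | 30 °C |  | 15 d |
| elm | 0.10 M | 0.0500 M | 10 µM | 5 °C |  | 15 d |
| maple | 0.10 M | 0.0500 M | 10 µM |  | at −20 °C until 8.0 d, from then on at 30 °C | 15 d |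

| run | time / d | product / % |
|---|---|---|
| Saturday's | 1.25 | 16 |
| Saturday's | 4.00 | 40 |
| Saturday's | 6.00 | 51 |
| Saturday's | 10.0 | 70 |
| Saturday's | 15.0 | 84 |
| Saturday's | 20.0 | 87 |
| Friday's | 0.333 | 61 |
| Friday's | 1.25 | 85 |
| Friday's | 1.67 | 89 |
| Friday's | 3.00 | 88 |
| Friday's | 4.00 | 90 |
| Friday's | 6.00 | 86 |

(scatter of a reading: 2 percentage points)

- the numbers in the tables scatter with a standard deviation of 2 percentage points

- which flask leads in amount of product, in percent of the starting material charged ("all alike" within 1.5 percentage points) (cedar / oak / elm / maple / all alike)
- how much product is there at the end, in percent of the starting material charged: cedar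
- how much product is there at the end, in percent of the starting material charged: oak
- how much product is there at the end, in percent of the starting material charged: elm
- how much product is there at the end, in percent of the starting material charged: maple

1. Read the rate on Saturday's run, in fractions of the charge. Over the first 1.25 d it makes 0.128 d⁻¹.
2. Read the slowing. Between 10.0 d and 15.0 d the rate is 0.0280 d⁻¹, slower than at the start by a factor of 4.57.
3. Split that factor. The part of the charge not yet product falls from 0.920 to 0.230, a factor of 4.00. The remaining factor is 1.14; with a scatter of 2 points on each reading, I give it no weight.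
4. So I read this slowing as delaying the end, and it says nothing of the end's height. For the height, turn to the leftover.
5. Take Friday's plateau from 1.67 d on: 0.882 of the charge, leaving 0.118. Bet that protic impurity takes this leftover one for one. Its charge, 0.500 of the starting material's, has room.
6. Divide the rate of loss by the rate of making, so that time drops out. This is the loss ratio, a selectivity factor: 0.133 on Friday's run.
7. Bet further that the making scales with free enzyme and the loss does not. Elm has the temperature of Friday's run and half its free enzyme, so its ratio is 0.266 and its product 0.790 of the charge.
8. Do the same for cedar. Saturday's last reading, taken as the end, gives 0.149, which becomes 0.0747 at cedar's free enzyme and product 0.930. This ignores cedar's being slightly warmer.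
9. Check that cedar finishes. Its 15 d counts like 30.0 d of Saturday's run, longer than that run's last reading.
10. At the free enzyme of these flasks, the ratio reads 0.0747 from the run at −25 °C and a higher 0.266 from the run at 5 °C, so I bet it climbs further at 30 °C. I put cedar above elm, oak below elm, and maple between cedar and oak.

The forecast differs: all alike, with 88% in each flask, since “Every flask should therefore sit at about 88%”.

The flasks give cedar 95.0%, oak 10.6%, elm 80.6% and maple 90.4%, so the leader is cedar.

    starting material + protic impurity → quenched substrate (k = 1.09 × 10⁻⁴ M⁻¹ s⁻¹, Ea = 78.0 kJ mol⁻¹)
    starting material + free enzyme → product + free enzyme, rate k2*[starting material]*[free enzyme]/(1 + ([starting material]/Km2) + ([product]/Kp2)) (0.142 M, 0.120 M, k = 3.07 M⁻¹ s⁻¹, Ea = 35.0 kJ mol⁻¹)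
    free enzyme → unfolded enzyme (k = 4.41 × 10⁻⁷ s⁻¹, Ea = 198 kJ mol⁻¹)
    (constants at 5 °C)

Elm holds 19.4% quenched substrate against 80.6% product at 15.0 d, a loss ratio of 0.241 where I reckoned 0.266. Cedar's ratio comes to 0.0473 where I reckoned 0.0747. Elm has come to rest as far as product goes: its starting material stands at 0% at 15.0 d, and at 150 d the product is still 80.6% and the quenched substrate 19.4%. Ten times the time still changes the free enzyme in elm, from 56.5% to 0.329% of its charge.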